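Two shares were asked of one new flask, an early one and a late one, and I reckoned each from its own readings in the earlier runs.

| flask | Z | remark | time |
|---|---|---|---|
| epsilon | 0.067 M | run made earlier |  |
| gamma | 0.15 M | run made earlier |  |
| flask | 0.10 M |  | 40 h |

| run | time / h | E / % | X / % | Z / % |
|---|---|---|---|---|
| epsilon | 2.50 | 6.7 | 2.7 | 30.2 |
| epsilon | 4.00 | 11.5 | 2.5 | 13.2 |
| epsilon | 8.00 | 18.8 | 9.9 | 1.7 |
| epsilon | 12.0 | 21.2 | 13.2 | 0.5 |
| epsilon | 20.0 | 21.7 | 17.4 | 0 |
| epsilon | 30.0 | 23.0 | 23.5 | 0 |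
| gamma | 5.00 | 13.6 | 4.1 | 10.5 |
| gamma | 10.0 | 17.7 | 11.2 | 0.2 |
| gamma | 15.0 | 21.0 | 14.8 | 0 |
| gamma | 20.0 | 20.0 | 20.0 | 0.5 |
| gamma | 25.0 | 22.5 | 20.1 | 0 |
| gamma | 30.0 | 23.2 | 21.9 | 0.9 |

(readings scatter by 1 percentage point)

- what was read earlier has a scatter of 1 percentage point, one standard deviation

- share of E in E plus X at 1.0 h
- share of E in E plus X at 40 h

First I asked whether the charge mattered. A single reading of Z gave its half-life in each run:

epsilon: 1.37 h
gamma: 1.54 h

The gamma charge was twice the epsilon charge, yet these readings lay close, so the loss of Z looked first-order and I pooled the percentages of both runs.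

The time 1.0 h lies inside one half-life, and no reading stands there, so I took the nearest ones, up to 5.00 h. Their shares ran 71.3%, 82.1% and 76.8%, with no steady drift. Pooled E over pooled E plus X, my early share (an early selectivity), came to:

77.4%

At 20.0 h, about 14.6 half-lives on, Z read at most 0.5%. I pooled the readings from then on in the same way:

51.8%

That stood 26 percentage points below the early share, and I carried it to 40 h. The weak link was assuming the share had stopped falling. It read 52.7%, 52.8%, then 50.4%. With the scatter given I could not tell that fall from none, so I kept the figure.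

The forecast, unlike my reckoning, said 85% and 48%, its early figure “rising towards earlier times if X lags E”. The flask gave 78.4% at 1.0 h and 53.4% at 40 h.

    D → X (k = 6.10 × 10⁻⁵ s⁻¹)
    X ⇌ J (K = 0.350, k = 1.70 × 10⁻⁵ s⁻¹)
    X → G (k = 1.10 × 10⁻⁵ s⁻¹)
    L ⇌ D (K = 0.660, k = 1.30 × 10⁻⁵ s⁻¹)
    Z → Q (k = 3.40 × 10⁻⁵ s⁻¹)
    Q → X (k = 2.20 × 10⁻⁵ s⁻¹)
    D → Q (k = 6.40 × 10⁻⁶ s⁻¹)
    Z → L (k = 1.00 × 10⁻⁴ s⁻¹)
    Q → E (k = 8.80 × 10⁻⁵ s⁻¹)

My early share lay 1.0 point below the flask's value at 1.0 h. Q passes on to E and to X, and E's part of that split is 80.0%. With the loss of Z to Q struck out, the flask's share at 1.0 h dropped from 78.4% to 0.808%, so that loss is the main reason for the flask's share at that time. Carried to the neighbour flask charged with 0.25 M, my early share lies 1.0 point below that flask's 78.4% at 1.0 h.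

(All runs are simulated on assumed constants; scatter was added.)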